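Two questions stand: a row of shares of target and the shape of that row.

| setting | eta | Sunday's | Thursday's | Saturday's |
|---|---|---|---|---|
| substrate | 0.0010 M | 0.0010 M | 0.0020 M | 0.0040 M |
| reagent | 2 equiv | 1.30 equiv | 1.30 equiv | 1.30 equiv |
| free catalyst | 5 mol% | 5 mol% | 5 mol% | 5 mol% |
| second catalyst | 4 mol% | 4 mol% | 4 mol% | 4 mol% |
| remark | run made earlier |  |  |  |
| time |  | 2.5 min | 2.5 min | 2.5 min |

- eta (time / s: target / %, side product / %): 10.0: 5.3, 0.6; 20.0: 14.7, 4.6; 30.0: 25.0, 7.1

(scatter of a reading: 0.5 percentage points)

1. share of target in all that became target or side product for Sunday's, Thursday's, Saturday's, in this order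
2. how that number moves from the first to the last of them (hardly changes / falls, then rises / falls all the way / rises all the way / rises, then falls)

Reagent is charged at 1.30 equiv. Taken one to one, its charge exceeds that of substrate, so substrate is the limiting reagent and the ledger is kept on substrate. The eta run had 32.1% of its substrate in the two products at 30.0 s. At the pace of its last interval, taken over to these flasks, the remainder needs 53.0 s, less than the 2.5 min allowed, so the ledger is treated as closed.

The eta run's reading at 30.0 s gives 25.0% of target and 7.1% of side product, a selectivity factor of 3.52 target per side product, with a scatter of 0.5 percentage points on each reading. One run cannot test the supposition made here: both products grow from one shared species, which turns to side product by itself and to target on meeting second catalyst, with the reagent's step fast. Target per side product then follows [second catalyst]. Dividing the reading by the [second catalyst] charged in the eta run gives the capture number, target per side product for each mole per litre of second catalyst charged, itself a reading with that scatter: 88000 M⁻¹.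

The entries for what becomes target or side product, with [second catalyst] as charged, are:

Sunday's: [second catalyst] 4.00 × 10⁻⁵ M, ratio 3.52, share 77.9%

Thursday's: [second catalyst] 8.00 × 10⁻⁵ M, ratio 7.04, share 87.6%

Saturday's: [second catalyst] 1.60 × 10⁻⁴ M, ratio 14.1, share 93.4%

This reckoning rises. The forecast differs: it gives 78%, 78%, 78%, so hardly changes, holding that “any concentration trend would be a guess”.

The flasks give 74.2%, 85.2%, 92.0%: rises all the way.

    substrate + free catalyst → free catalyst + open intermediate (k = 560 M⁻¹ s⁻¹)
    2 substrate → homo dimer (k = 16.0 M⁻¹ s⁻¹)
    reagent + catalyst intermediate → second catalyst + target (k = 450 M⁻¹ s⁻¹)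
    second catalyst + open intermediate ⇌ catalyst intermediate (K = 39000 M⁻¹, k = 2600 M⁻¹ s⁻¹)
    open intermediate → side product (k = 0.0220 s⁻¹)

On Sunday's, at 1.25 min, second catalyst stood at 85.4% with 14.6% held as catalyst intermediate, while on Saturday's at 1.25 min it stood at >99.9%. The capture number of 88000 M⁻¹, put to the [second catalyst] charged on Saturday's, gives a share of 93.4%, which is 1.4 points above the 92.0% of Saturday's flask.

(All runs stem from a simulated flask for an exercise; scatter was added.)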